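## The problem

Target 14 is a 4H-pyran-4-one in which every ring carbon is substituted (numbering used throughout: O1, C2-OMe, C3-Et, C4=O, C5-Et, C6-alkyl); C6 carries an unbranched chain C1'-C11' whose only stereocentre, C10', is an (S)-configured secondary acetate. No ring carbon bears hydrogen, so the four substituents must arrive together with the ring atoms. The 2-methoxy-4-pyranone is one of two O-methyl isomers of an ambident 4-hydroxy-2-pyranone, so every closure at O1-C2 by lactonisation leaves a methylation that must find the right oxygen. The carbonyl carbon that becomes C6 has a methylene group on either side (C5 and C1'), so enolate chemistry on the corresponding ketone cannot tell the ring side from the chain side. C10' lies nine methylene groups from the ring: nothing in the molecule can control it, it controls nothing, and it must be bought or set by a reagent or enzyme that tells methyl from a long chain. The acetate does not survive enolates, dianions, organolithium reagents or methoxide, and the vinylogous carbonate O1-C2(OMe)=C3-C4=O is open to nucleophiles at C2 and to demethylation by acid, which argues for a late, neutral ring construction. The feature that makes the key step possible is a repeat inside the ring: C5(Et)-C4(=O) and C3(Et)-C2(OMe) are two head-to-tail copies of the same unit Et-C-C-O, attached to the acyl unit C6-O1 that ends the chain. The ring is therefore the sum of one acyl chloride (11) and two molecules of one alkyne, 1-methoxybut-1-yne (4), less the methyl group of the first alkyne and the chlorine of 11.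

## Retrosynthesis

**14 to 13 and 4.** The bonds C3-C4 and O1-C2 are cut in a retro hetero-[4+2] step. O1=C6-C5=C4 becomes the oxadiene of acylketene 13, and C2-C3 becomes the triple bond of 4. The neighbouring cut at O1-C2 alone (lactonisation) brings the methylation problem with it. Here the methoxy group is bound to C2 before the ring exists, and the ring closes at a C-C bond between the only donor carbon of 4 and the ketene carbon. The precursor has no ring and two substituents fewer. The forward reaction must prefer six-membered closure over [2+2] addition, and it must run without acid, base or nucleophile because the acetate is already in place.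

**13 to 11 and 4, by way of 12.** The bond C5-C6 is cut, together with the O-CH3 bond at what becomes the C4 oxygen. The piece C4-C5(Et) of 13 is again 4, acylated at its donor carbon. The chloride that leaves 11 is the nucleophile that takes the methyl group off 12. The neighbouring cut C4-C5 would require acylating a ketone enolate that cannot be formed regioselectively. The repeat mirrors a polyketide assembly of one fatty acyl starter and two C4 extender units. Both halves use the same reagent under the same neutral conditions, so they are merged into one operation, step 6. Its precursor 11 is an acyclic, monofunctional acyl chloride, and three ring bonds and all four substituents are set at once. The acylation must outrun the destruction of 4 by traces of acid, and 11 must not attack 14.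

**11 to 10 to 9.** After the functional group change from 11 to 10, the carboxyl carbon (later C6) is traced to the inner carbon of the terminal alkene of 9, through cleavage of C12=C13. An alkene is the carboxyl equivalent that passes through the Grignard chemistry of the next cut without a protecting group, at the cost of one lost carbon. The forward reaction must cleave the alkene to the acid in one step without touching the acetate.

**9 to 8 to 7 and 6.** After removal of the acetyl group, the bond C8'-C9' (C3-C4 of 8) is cut. This is the bond next but one to the stereocentre, so the cut leads to epoxide 6, in which C10' is bought with the right configuration. The neighbouring cuts C9'-C10' and C10'-C11' would have to create the centre by asymmetric addition to an aldehyde. The precursors are 6 and Grignard reagent 7, made from bromide 5. The forward reaction must attack only the CH2 terminus of 6, so that no bond to C10' is broken.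

**4 to 3 and 2, and 3 from 1.** The bond between the alkyne carbon and the CH2 of the ethyl group is cut. This gives acetylide 3 and halide 2, and 3 comes from chloro acetal 1 by double elimination. Cutting the C-O bond instead would require substitution at an sp carbon. All three precursors are bulk chemicals. The forward reaction must run elimination and alkylation in one flask.

## Roads not taken

**Alternative 1:** (the most obvious route) The cut is at O1-C2 and at the O-CH3 bond.
- Forward: methyl 2-ethyl-3-oxohexanoate A1 is turned into its dianion and acylated at C4 with the side-chain acyl unit to give triketo ester A2. Base-induced lactonisation gives the 4-hydroxy-2-pyranone A3. The forward key step is O-methylation of A3 at the lactone carbonyl oxygen.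
- The dianion would destroy the acetate, so C10' must travel as a silyl ether (as drawn in A2 and A3), and deprotection and acetylation are added at the end.
- The acylation takes place at a secondary, ethyl-bearing carbanion and gives a product more acidic than A1, so part of the dianion is spent as base.
- The methylation meets an ambident system whose C4 oxygen is the more accessible one. Only very hard and hazardous methylating agents reach the other oxygen, and competing attack at C4-O must be dealt with at the last ring step. In step 6 this question cannot arise.

**Alternative 2:** The cut is at C6-C1' and uses the near-symmetry of the ring.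
- Forward: 3,5-diethyl-2,6-dimethoxy-4H-pyran-4-one A4 is desymmetrised by conjugate addition-elimination of the side-chain organolithium A5 at C6, which gives A6.
- A4 itself must be built by ring closure and double O-methylation, so the ambident problem returns.
- A5 forces the same exchange of acetate for silyl ether as in Alternative 1, and it needs a C11 halide with the stereocentre that is no shorter to make than 10.
- A6 still holds a second vinylogous leaving group at C2 and the C4 carbonyl, so a second substitution and 1,2-addition compete with the wanted single one.
- The chosen plan makes the C6-chain bond obsolete, since C6 is the carboxyl carbon of the chain.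

**Alternative 3:** The cut is at the C10'-O bond (C-H oxidation).
- Forward: dodecanoyl chloride A7 would give 3,5-diethyl-2-methoxy-6-undecyl-4H-pyran-4-one A8 by the same ring construction. A cytochrome P450 monooxygenase of the subterminal fatty acid hydroxylase class would oxidise C10'-H to alcohol A9, which is then acetylated. On paper this is the shortest route.
- Enzymes of this class hold their substrates by a carboxylate that A8 lacks.
- As a class they spread oxidation over the last three methylene groups.
- There is no structural reason to expect the S sense at C10'.
- The two ethyl groups and the O-methyl group are further sites for oxidation.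
- The route would stack a second uncertain step on the first, whereas C10' can be bought in 6 with the right configuration.

Key step: step 6

Remark: the centre written [C@H] in the given SMILES is C10' and reads as S (O > C9' > C11' > H). No step breaks a bond to it, so the configuration of 6 is carried through unchanged.

## Steps

Step 1
Reactants: 1 2-chloro-1,1-dimethoxyethane; 2 bromoethane
Product: 4 1-methoxybut-1-yne, via sodium methoxyacetylide 3 (not isolated)
Conditions: NaNH2 (3.1 equiv), liq. NH3, -33 °C; then 2, -33 °C; NH3 evaporated, cold brine, distillation
Reagents that add atoms: none
Why: Twofold 1,2-elimination (HCl and MeOH) from the α-chloro acetal and deprotonation by NaNH2 give acetylide 3, which is alkylated by SN2 attack on 2 in the same flask; this is the standard preparation of 1-alkoxyalk-1-ynes and is established for the ethoxy analogue with the same halide.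

Step 2
Reactants: 5 10-bromodec-1-ene; 6 (S)-2-methyloxirane
Product: 8 (2S)-tridec-12-en-2-ol, via dec-9-enylmagnesium bromide 7 (not isolated)
Conditions: Mg, THF, rt to 40 °C; CuI (10 mol %), -30 °C; 6, -30 to 0 °C; sat. aq. NH4Cl
Reagents that add atoms: none
Why: Copper-catalysed SN2 opening of a terminal epoxide by a Grignard reagent takes place at the unsubstituted carbon. The C-O bond at the stereocentre is not touched, so C2 of 8 keeps the configuration of 6, and the descriptor stays S because the order O > CH2 > CH3 > H is unchanged.

Step 3
Reactants: 8 (2S)-tridec-12-en-2-ol
Product: 9 (2S)-tridec-12-en-2-yl acetate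
Conditions: Ac2O (1.5 equiv), Et3N (2 equiv), DMAP (5 mol %), CH2Cl2, 0 °C to rt
Reagents that add atoms: acetic anhydride, CC(=O)OC(C)=O
Why: DMAP-catalysed acylation of a secondary alcohol proceeds with retention, because only the O-H bond is broken. The final ester is installed here and serves as its own protecting group in all later steps.

Step 4
Reactants: 9 (2S)-tridec-12-en-2-yl acetate
Product: 10 (11S)-11-acetoxydodecanoic acid
Conditions: RuCl3·xH2O (2 mol %), NaIO4 (4.1 equiv), MeCN/EtOAc/H2O, rt
Reagents that add atoms: sodium periodate, [Na+].[O-]I(=O)(=O)=O
Why: Oxidative cleavage of a terminal alkene by catalytic RuO4, regenerated by periodate, takes C12=C13 to the carboxylic acid with loss of C13. The acetate and the saturated chain are inert, and MeCN keeps the catalyst from being bound by the carboxylic acid.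

Step 5
Reactants: 10 (11S)-11-acetoxydodecanoic acid
Product: 11 (11S)-11-acetoxydodecanoyl chloride
Conditions: (COCl)2 (1.3 equiv), DMF (1 mol %), CH2Cl2, 0 °C to rt; evaporated three times with toluene, used crude
Reagents that add atoms: oxalyl chloride, O=C(Cl)C(=O)Cl
Why: DMF-catalysed formation of the acid chloride gives only gaseous by-products, which can be stripped completely; this matters because step 6 does not tolerate HCl. The acetate and C10' are inert.

Step 6
Reactants: 11 (11S)-11-acetoxydodecanoyl chloride; 4 1-methoxybut-1-yne (two molecules enter the product)
Product: 14 (2S)-11-(3,5-diethyl-6-methoxy-4-oxo-4H-pyran-2-yl)undecan-2-yl acetate, via chloro enol ether 12 (not isolated), via acylketene 13 (not isolated)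
Conditions: 4 (3 equiv), 2,6-di-tert-butyl-4-methylpyridine (0.1 equiv), ClCH2CH2Cl, 11 added slowly at 0 °C, then 70 °C under a cold reflux condenser with Ar sweep
Reagents that add atoms: none
Why: Proposed new method: The only nucleophilic carbon of 4, the alkyne carbon that bears ethyl, attacks the acyl carbon of 11 (bond C5-C6), and chloride leaves and returns to the O-methylketenium carbon to give 12, which parallels the known C-acylation of ynamines and of ketene acetals by acid chlorides. Chloride then removes the O-methyl group from the ionised form of 12 by SN2 attack, the same dealkylation that ends the acylation of ketene acetals, and acylketene 13 results. A second molecule of 4 adds with the same carbon to the ketene carbon of 13 (bond C3-C4), and the enolate oxygen O1 of the zwitterion closes on the digonal ketenium carbon C2 (6-endo-dig, the second bond of a formal hetero-[4+2] cycloaddition in which O1=C6-C5=C4 is the four-atom part). The closest known reaction type is the cycloaddition of thermally generated α-oxoketenes to ynamines, alkoxyalkynes and enol ethers, which gives 4-pyranones; what is new is that the oxoketene is made in the same flask from the acid chloride and the same alkyne. No stereocentre is formed, and C10' is untouched because the medium holds no base and no nucleophile for the acetate. Regioselectivity needs no control element beyond polarity: in both C-C bond formations the donor carbon of 4 meets the most electrophilic carbon present, so methoxy can end only at C2 and the ethyl groups only at C3 and C5. Periselectivity for the six-membered ring over [2+2] addition at the ketene C=C bond rests on the s-cis oxadiene that 13 can adopt and on the gain of the cross-conjugated pyranone. Slow addition of 11 to an excess of 4 keeps 11 away from the basic C4 oxygen of 14, the hindered pyridine takes up traces of HCl that would hydrochlorinate 4, and the methyl ether of 4 has no β-hydrogen and so cannot fragment by a retro-ene path at 70 °C.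

## Compound list

1 | 2-chloro-1,1-dimethoxyethane | COC(CCl)OC | starting material
2 | bromoethane | CCBr | starting material
3 | sodium methoxyacetylide | [Na+].[C-]#COC | intermediate
4 | 1-methoxybut-1-yne | CCC#COC | intermediate
5 | 10-bromodec-1-ene | C=CCCCCCCCCBr | starting material
6 | (S)-2-methyloxirane | C[C@H]1CO1 | starting material
7 | dec-9-enylmagnesium bromide | C=CCCCCCCCC[Mg]Br | intermediate
8 | (2S)-tridec-12-en-2-ol | C=CCCCCCCCCC[C@H](C)O | intermediate
9 | (2S)-tridec-12-en-2-yl acetate | C=CCCCCCCCCC[C@H](C)OC(C)=O | intermediate
10 | (11S)-11-acetoxydodecanoic acid | OC(=O)CCCCCCCCC[C@H](C)OC(C)=O | intermediate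
11 | (11S)-11-acetoxydodecanoyl chloride | ClC(=O)CCCCCCCCC[C@H](C)OC(C)=O | intermediate
12 | (2S)-14-chloro-13-ethyl-14-methoxy-12-oxotetradec-13-en-2-yl acetate (alkene geometry open) | CCC(C(=O)CCCCCCCCC[C@H](C)OC(C)=O)=C(Cl)OC | intermediate
13 | (2S)-13-ethyl-12,14-dioxotetradec-13-en-2-yl acetate (acylketene) | CCC(=C=O)C(=O)CCCCCCCCC[C@H](C)OC(C)=O | intermediate
14 | (2S)-11-(3,5-diethyl-6-methoxy-4-oxo-4H-pyran-2-yl)undecan-2-yl acetate | CCc1c(CCCCCCCCC[C@H](C)OC(C)=O)oc(OC)c(CC)c1=O | target

## Step count and least certain steps

Total step count: 6. Longest linear sequence: 5 steps (steps 2 to 6: 5, 8, 9, 10, 11, 14). Step 1 is the side branch.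

**Step 6 (key step, carries the label).** Three things are most likely to go wrong.
- The first acylation may be too slow without a Lewis acid, so that acid-induced hydrochlorination and oligomerisation of 4 take over.
- The first adduct may close through its oxygen (formal [2+2] addition at the C=O bond followed by ring opening) instead of losing chloride.
- Unreacted 11 may acylate the C4 oxygen of the product, with loss of the methyl group at C2.

All three stem from the presence of the acyl chloride during ring formation. The fallback uses known chemistry: it makes the two C-C bonds separately and sets the acylketene free by a retro-[4+2] reaction. It sets out from 11. Acylation of the lithium enolate of tert-butyl butanoate (LDA, THF, -78 °C, two equivalents of enolate) gives tert-butyl (13S)-13-acetoxy-2-ethyl-3-oxotetradecanoate F1. Acetone, Ac2O and catalytic H2SO4 turn this into (2S)-11-(5-ethyl-2,2-dimethyl-4-oxo-4H-1,3-dioxin-6-yl)undecan-2-yl acetate F2. Heating F2 with 4 in toluene at 110 °C releases acetone and comes back to the route at 13, which is taken up by 4 to give 14 in a medium free of chloride and acyl chloride.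

**Step 1.** The volatile product may be lost with the evaporating ammonia. Ethylation may also be incomplete, which leaves a hazardous terminal alkyne in the distillate. The fallback builds the alkynyl ether in THF from a C2 unit of another oxidation pattern. It sets out from 2, with trichloroethene in place of 1. Potassium methoxide (KH, MeOH, THF) and trichloroethene give (E)-1,2-dichloro-1-methoxyethene F3. n-BuLi (2.2 equiv, -78 °C) converts it by elimination and chlorine-lithium exchange into lithium methoxyacetylide F4. F4 is alkylated with 2 in THF/DMPU, which comes back to the route at 4.

**Step 2.** Bromide from the Schlenk equilibrium may open the epoxide (halohydrin formation), and Wurtz coupling may occur while the Grignard reagent forms; both consume 5 and 6. The fallback sets the stereocentre by an enzyme instead of buying it. It sets out from 5. Alkylation of ethyl acetoacetate (NaOEt, EtOH) gives ethyl 2-acetyldodec-11-enoate F5. Saponification and decarboxylation give tridec-12-en-2-one F6. An NAD(P)H-dependent alcohol dehydrogenase that delivers hydride to the Re face (propan-2-ol as co-substrate, buffer, 30 °C) tells methyl from the long chain and comes back to the route at 8.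

**Step 4.** The oxidation may stall at the aldehyde stage when the catalyst is deactivated, and the chain may be shortened by over-oxidation through the enol of that aldehyde. The fallback carries the carboxyl group from the start and needs no oxidation. It sets out from 6. The dianion of non-8-ynoic acid (n-BuLi, 2 equiv, THF/DMPU) opens 6 at the CH2 terminus to give (11S)-11-hydroxydodec-8-ynoic acid F7. Hydrogenation (H2, Pd/C, EtOAc) gives (11S)-11-hydroxydodecanoic acid F8. Acetylation (Ac2O, pyridine, aqueous work-up) comes back to the route at 10 and replaces steps 2 to 4.

## Further compounds

F1 | step 6 | tert-butyl (13S)-13-acetoxy-2-ethyl-3-oxotetradecanoate | CCC(C(=O)OC(C)(C)C)C(=O)CCCCCCCCC[C@H](C)OC(C)=O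
F2 | step 6 | (2S)-11-(5-ethyl-2,2-dimethyl-4-oxo-4H-1,3-dioxin-6-yl)undecan-2-yl acetate | CCC1=C(CCCCCCCCC[C@H](C)OC(C)=O)OC(C)(C)OC1=O
F3 | step 1 | (E)-1,2-dichloro-1-methoxyethene | CO/C(Cl)=C\Cl
F4 | step 1 | lithium methoxyacetylide | [Li+].[C-]#COC
F5 | step 2 | ethyl 2-acetyldodec-11-enoate | CCOC(=O)C(CCCCCCCCC=C)C(C)=O
F6 | step 2 | tridec-12-en-2-one | CC(=O)CCCCCCCCCC=C
F7 | step 4 | (11S)-11-hydroxydodec-8-ynoic acid | OC(=O)CCCCCCC#CC[C@H](C)O
F8 | step 4 | (11S)-11-hydroxydodecanoic acid | OC(=O)CCCCCCCCC[C@H](C)O
A1 | alternative 1 | methyl 2-ethyl-3-oxohexanoate | CCCC(=O)C(CC)C(=O)OC
A2 | alternative 1 | methyl (15S)-15-[(tert-butyldimethylsilyl)oxy]-2,4-diethyl-3,5-dioxohexadecanoate | COC(=O)C(CC)C(=O)C(CC)C(=O)CCCCCCCCC[C@H](C)O[Si](C)(C)C(C)(C)C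
A3 | alternative 1 | 6-[(10S)-10-[(tert-butyldimethylsilyl)oxy]undecyl]-3,5-diethyl-4-hydroxy-2H-pyran-2-one | CCc1c(O)c(CC)c(CCCCCCCCC[C@H](C)O[Si](C)(C)C(C)(C)C)oc1=O
A4 | alternative 2 | 3,5-diethyl-2,6-dimethoxy-4H-pyran-4-one | CCc1c(OC)oc(OC)c(CC)c1=O
A5 | alternative 2 | [(10S)-10-[(tert-butyldimethylsilyl)oxy]undecyl]lithium | [Li]CCCCCCCCC[C@H](C)O[Si](C)(C)C(C)(C)C
A6 | alternative 2 | 6-[(10S)-10-[(tert-butyldimethylsilyl)oxy]undecyl]-3,5-diethyl-2-methoxy-4H-pyran-4-one | CCc1c(CCCCCCCCC[C@H](C)O[Si](C)(C)C(C)(C)C)oc(OC)c(CC)c1=O
A7 | alternative 3 | dodecanoyl chloride | CCCCCCCCCCCC(=O)Cl
A8 | alternative 3 | 3,5-diethyl-2-methoxy-6-undecyl-4H-pyran-4-one | CCCCCCCCCCCc1oc(OC)c(CC)c(=O)c1CC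
A9 | alternative 3 | 3,5-diethyl-6-[(10S)-10-hydroxyundecyl]-2-methoxy-4H-pyran-4-one | CCc1c(CCCCCCCCC[C@H](C)O)oc(OC)c(CC)c1=O
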